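## Structural features

The target is a labdane: a trans-fused decalin (ring A = C1–C5/C10, ring B = C5–C10) with an exocyclic C8=C17 methylene, a C9 side chain (C11–C16) ending in an (E)-C13=C14 trisubstituted alkene whose allylic C15 oxygen carries a palmitoyl group, and a free C19 carboxylic acid on C4. Four stereocentres run along the ring fusion, C4–C5–C10–C9 (4S,5R,9S,10R): C4 and C10 are quaternary, the C19 carboxyl and the C20 methyl are both axial on the β face, and H5 and H9 are α, so the side chain is equatorial. The fragile groups are the allylic palmitate (ionisation or displacement at C15, acyl transfer under base, zerovalent palladium), the exocyclic alkene (acid-induced migration into ring B) and the neopentyl axial acid, which cannot be freed from a simple alkyl ester under conditions the palmitate survives. The side chain and the acylation are routine; the real difficulty is ring A, where two quaternary carbons flank the ring-fusion carbon C5 and the fusion must be trans. The key step exploits the fact that C5 is an unfunctionalised methylene of ring B bonded to quaternary C10: a carbenoid at C4, at the end of the C1–C3 chain on C10, finds no hydrogen at the 1,5-position and reaches the C5–H bonds through a six-membered transition state, closing ring A by the C4–C5 bond. The C8 carbonyl of the ring B precursor deactivates the competing C9–H bond, and the equatorial C9 side chain decides which C10 substituent is axial and so transmits the ring-fusion geometry.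

## Logic of the disconnections

34 ⇒ 33. The O–CH2 bond of the C19 ester is cut last. A free acid cannot pass through the organometallic steps, and a simple alkyl ester at this hindered axial position cannot be cleaved next to the palmitate. A 2-silylethyl ester fragments on attack at silicon, away from the carbonyl. The forward step must leave the allylic ester alone.

33 ⇒ 31 + 32. The acyl–O bond at C15 is cut so that the sensitive allylic ester appears only after all metal-mediated steps. This removes sixteen carbons in one move. The forward step is a plain O-acylation, and 31 comes from 30 by O–Si cleavage under mild acid, which the silylethyl ester tolerates.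

30 ⇒ 24 + 28. The C12–C13 sp3–sp2 bond is cut. The alkene geometry is then fixed in a four-carbon fragment and transferred with retention. The forward step needs an alkylzinc reagent that tolerates the ester and the exocyclic alkene, and a coupling faster than β-hydride elimination.

28 ⇒ 26 ⇒ 25. The C–I and C–H bonds across the alkyne and the O–Si bond are cut. The forward hydrometalation must be syn and must place the metal on the carbon remote from oxygen.

24 ⇒ 23 ⇒ 22. The C12–I and O–Si bonds are interchanged. The halide is introduced only after the C8 carbonyl is gone, because a 4-halo ketone would close a cyclopropane under base.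

22 ⇒ 20. The C4–C18 bond is cut. Both C4 epimers of 20 converge on one enolate, so the uncontrolled centre of the key step is repaired here. The forward step needs complete enolisation of a hindered ester, attack from the α face, and no other acidic site in the molecule.

20 ⇒ 19. The C8=C17 bond is cut. The ketone has done its work (assembly of C9/C10, deactivation of C9–H) and must be removed before the ester is enolised.

19 ⇒ 18. The C4–C5 bond is cut, opening ring A. The bicycle with four stereocentres reduces to a cyclohexanone with two. The forward insertion must beat the 1,2-hydride shift from C3, and must select the equatorial C5–H bond over the axial one, which is also within reach and would give the cis isomer. Quaternary C10 excludes only the five-membered insertion. Checked atom by atom against 34, C9 and C10 of 18 and C5, C9 and C10 of 19 have the target configuration, and C4 of 19 is drawn with the ester equatorial (α). No stereodescriptor needed correction.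

18 ⇒ 17 ⇒ 12 + 16. The C=N2 bond, with loss of an acetyl group, and the C3–C4 bond are cut. A diazo transfer to a simple ester would need a strong base that enolises the ring ketone first. An acetoacetate is acidic enough for an amine base and loses its acetyl group in the transfer. The chain therefore ends in a primary chloride, and the ester is chosen as the silylethyl ester from the outset. The forward steps must C-alkylate without epimerising C9.

16 ⇒ 13 + 14. The ester C–O bond is cut; acetoacetylation through the ketene.

12 ⇒ 11 ⇒ 9. The O–Si bond is cut and the allyl group is shortened by one carbon. Allyl iodide is the reactive stand-in for a 2-oxyethyl electrophile. The forward reduction must take the aldehyde and leave the ketone.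

9 ⇒ 5 + 6 + 7. The C10–C20 and C9–C11 bonds are cut. Catalytic conjugate addition sets C10 and gives the C9 enolate regiospecifically. Control at C9 is weak, because methyl and the chain differ little in size. C9 purity matters, because the C9 epimer would place the tether axial and lead to the cis-decalin.

5 ⇒ 4 ⇒ 1 + 2. The C–Cl bond and the C10–C1 bond are cut (1,2-addition and transposition). The chloride is a latent leaving group that survives steps 3–5 without protection.

## Other disconnections considered

Alternative 1: The cut lies in the side chain only: C13–C16, C14–C15 and the O-acyl bond, leading back to the terminal alkyne A2 (C12–C13≡C14H on the finished bicycle). Forward, Cp2ZrCl2-catalysed syn-methylalumination puts methyl on C13 and aluminium on C14. The alkenylalane, as its butyl ate complex, adds to formaldehyde, and the alkoxide is acylated by palmitoyl chloride in the same flask to give A1, which is the same compound as 33. In its favour: the syn addition fixes the E geometry, three bonds form in one flask, no alkenyl iodide has to be made, and A2 would come from 24 in one step. Against it here: it builds no ring and no stereocentre and so leaves the ring A problem untouched. Excess Me3Al must coexist with the ester, and acylating an aluminate alkoxide beside residual Al–C bonds invites alkyl transfer to the acid chloride. On stereocontrol of C13=C14 it is the equal of the chosen coupling, since both are stereospecific. On step economy it is the better: two operations from 24 against three on the main line plus two for 28. The chosen coupling separates the events and keeps organoaluminium species away from the acylation, which is judged more robust. The stepwise form of this alternative serves as the fallback for step 16.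

Alternative 2: The cut removes C5–C10 and C8–C9 together, leading to the acyclic tetraene A4, an (E)-β-methyl enoate tethered through C1–C4 to an (E,E)-diene. Forward, an intramolecular Diels–Alder reaction closes rings A and B to the octalin diester A3. In its favour: two rings and the C5, C9 and C10 centres form at once, the E-enoate geometry places the C11 ester cis to C20 as required, and the reaction type is well known; on precedent it is the better plan. Against it here: the dienophile is trisubstituted and sluggish. Facial and cis/trans selectivity rest on a pre-existing acyclic quaternary C4 whose methyl and ester differ little, and that centre must itself be made enantioselectively in an open chain. After the cycloaddition C11 is a carboxyl carbon needing one-carbon homologation, C6=C7 must be reduced, C17 must be turned into the methylene, and two methyl esters must be told apart. On structure it is more convergent, two rings against one. On mechanism it is more predictable in outcome but weaker in stereocontrol than the catalyst-set C10 of the chosen plan. On step economy it is expected to be longer after the key step, because 19 already carries C8 and C12 at the right oxidation levels.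

Alternative 3: The cut removes C5–C10, leaving the ten-membered carbocycle A6 with an exocyclic C10=CH2 and a C4=C5 enoate. Forward, Fe(acac)3 and PhSiH3 deliver a hydrogen atom to the methylene carbon. The tertiary C10 radical adds across the ring to C5, and the C4 radical is reduced to give the trans-decalin ester A5 as C4 epimers. In its favour: the angular methyl and quaternary C10 form under mild conditions, and a nucleophilic tertiary radical adding to an enoate is polarity-matched, with no hydride-shift competitor; as a reaction class it is the better behaved. A5 maps onto 19 apart from the C8 oxidation level and one protecting group, so the later C4 methylation is the same; on that point the two plans are equal. Against it here: a stereodefined medium ring is costly to assemble, and the C5/C10 outcome depends on the ring conformation. Simple reduction of the alkene competes, and the transannular version is itself without close precedent. On step economy the chosen plan is expected to be shorter, since 18 is reached in eight steps.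

Key step: step 9

Remarks on the chemistry:
- Positions are given in labdane numbering.
- 17 is a mixture at C4; 19–21 are C4 epimers, drawn as the equatorial (4α) ester.
- In step 3 the ligand antipode is taken to be the one that gives (R)-configured C10 in 9.
- A6 is drawn with the (E)-enoate, ring carbons cis.
- trans-Communic acid is taken as purchasable for the fallback to step 9.

## Route

Step 1
Reactants: 1 3-chloropropan-1-ol; 2 3-ethoxycyclohex-2-en-1-one
Product: 4 3-(3-hydroxypropyl)cyclohex-2-en-1-one, via Normant-type Grignard reagent 3 (not isolated)
Conditions: i-PrMgCl, THF, −20 °C; Mg, reflux; 2, 0 °C to rt; 2 M HCl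
Reagents that add atoms: water, O
Why: 1,2-Addition of the alkoxide-masked Grignard reagent to the vinylogous ester and acid-induced hydrolysis–dehydration (Stork–Danheiser transposition) place the C1–C3 chain on the future C10 without a protecting group.

Step 2
Reactants: 4
Product: 5 3-(3-chloropropyl)cyclohex-2-en-1-one
Conditions: PPh3, N-chlorosuccinimide, CH2Cl2, 0 °C to rt
Reagents that add atoms: N-chlorosuccinimide, O=C1CCC(=O)N1Cl
Why: Appel-type deoxychlorination of the primary alcohol through an alkoxyphosphonium ion; the chloride is inert to steps 3–5 and becomes the electrophile in step 7.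

Step 3
Reactants: 5; 6 trimethylaluminium; 7 allyl iodide
Product: 9 (2R,3R)-3-(3-chloropropyl)-3-methyl-2-(prop-2-en-1-yl)cyclohexan-1-one, via dimethylaluminium enolate 8 (not isolated)
Conditions: Cu(O2CC4H3S) (5 mol%), chiral BINOL-derived phosphoramidite (10 mol%), 6, Et2O, −30 °C; then MeLi, THF/DMPU, −30 °C; 7, −30 to 0 °C
Reagents that add atoms: none
Why: Copper–phosphoramidite-catalysed asymmetric conjugate addition of Me3Al sets quaternary C10 under catalyst control and gives the C8–C9 enolate regiospecifically; its lithium aluminate is C-allylated at C9 (enolate alkylation). Only a modest preference for allyl anti to the longer chain (cis to methyl) is expected, so the epimerisable C9 isomer is separated and recycled after DBU equilibration.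

Step 4
Reactants: 9
Product: 11 (2R,3R)-3-(3-chloropropyl)-2-(2-hydroxyethyl)-3-methylcyclohexan-1-one, via keto aldehyde 10 (not isolated)
Conditions: O3, CH2Cl2, −78 °C; PPh3, −78 to 0 °C; then NaBH4, MeOH, −78 °C
Reagents that add atoms: ozone, [O-][O+]=O
Why: Ozonolysis removes the terminal carbon and leaves C12 as an aldehyde, which borohydride at −78 °C should reduce far faster than the hindered ring ketone (chemoselective carbonyl reduction); the neutral conditions do not touch C9.

Step 5
Reactants: 11
Product: 12 (2R,3R)-2-{2-[(tert-butyldimethylsilyl)oxy]ethyl}-3-(3-chloropropyl)-3-methylcyclohexan-1-one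
Conditions: t-BuMe2SiCl, imidazole, CH2Cl2, 0 °C to rt
Reagents that add atoms: tert-butyldimethylsilyl chloride, CC(C)(C)[Si](C)(C)Cl
Why: Silylation of the primary alcohol in its open hydroxy-ketone form; the silyl ether lies out of reach of the later carbenoid and is cleaved by mild acid beside the silylethyl ester.

Step 6
Reactants: 13 2-(trimethylsilyl)ethan-1-ol; 14 2,2,6-trimethyl-4H-1,3-dioxin-4-one
Product: 16 2-(trimethylsilyl)ethyl 3-oxobutanoate, via acetylketene 15 (not isolated)
Conditions: xylenes, 135 °C, acetone distilled off
Reagents that add atoms: none
Why: Thermal cycloreversion of the dioxinone releases acetylketene, which the alcohol traps (acetoacetylation); this supplies C4 and C19 already as the fluoride-labile ester.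

Step 7
Reactants: 12; 16
Product: 17 2-(trimethylsilyl)ethyl 2-acetyl-5-[(1S,2R)-2-{2-[(tert-butyldimethylsilyl)oxy]ethyl}-1-methyl-3-oxocyclohexyl]pentanoate (both C4 epimers)
Conditions: NaH (less than 1 equiv relative to 16), NaI (cat.), DMF, 60–70 °C
Reagents that add atoms: none
Why: Iodide-assisted C-alkylation of the sodium acetoacetate enolate by the primary chloride (acetoacetic ester alkylation) forms C3–C4; the enolate is too weak a base to enolise the ring ketone, so C9 should keep its configuration.

Step 8
Reactants: 17
Product: 18 2-(trimethylsilyl)ethyl 5-[(1S,2R)-2-{2-[(tert-butyldimethylsilyl)oxy]ethyl}-1-methyl-3-oxocyclohexyl]-2-diazopentanoate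
Conditions: 4-acetamidobenzenesulfonyl azide, DBU, MeCN, 0 °C to rt
Reagents that add atoms: 4-acetamidobenzenesulfonyl azide, CC(=O)Nc1ccc(cc1)S(=O)(=O)N=[N+]=[N-]
Why: Deacylative (Regitz) diazo transfer: the acetoacetate C–H is the only site an amine base deprotonates, and the adduct loses the acetyl group to the sulfonamide, so the α-diazo ester forms beside the free ketone.

Step 9
Reactants: 18
Product: 19 2-(trimethylsilyl)ethyl (1R,4aS,5R,8aS)-5-{2-[(tert-butyldimethylsilyl)oxy]ethyl}-4a-methyl-6-oxodecahydronaphthalene-1-carboxylate and its (1S) epimer
Conditions: Rh2(O2CCPh3)4 (1 mol%), CH2Cl2, −78 °C, slow addition of 18, then to −20 °C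
Reagents that add atoms: none
Why: Proposed new method: Rh2(O2CCPh3)4 expels N2 from 18 to give an electrophilic dirhodium carbenoid at C4, which should insert into the equatorial C5–H bond through a concerted, hydride-transfer-like three-centre transition state with retention at C5; the closest known reaction type is the dirhodium-catalysed intramolecular C–H insertion of α-alkyl-α-diazo esters, which normally closes five-membered rings and has not been shown for a six-membered closure onto an unactivated cyclohexanone methylene. Ring A closes in a 1,6-sense through a chair-like transition state that spans the equatorial C10–C1 bond and the equatorial C5–H bond, the only ring size open because quaternary C10 bears no hydrogen. The new C5 centre is controlled by C10 and, through it, by C9: the equatorial C9 side chain keeps the C20 methyl axial and the tether equatorial, so the C4–C5 bond forms trans to C20 and the decalin is trans-fused. C4 is not controlled, and both epimers go on to step 11. The step needs insertion to beat the 1,2-hydride shift from C3, for which the bulky electron-rich triphenylacetate ligands, −78 °C, slow addition and a non-coordinating solvent are chosen. It also needs C5–H to be preferred over C9–H (deactivated by the adjacent carbonyl), over the primary C20–H bonds and over the CH2Si group of the ester (held away by the s-trans ester geometry), and the equatorial C5–H over the axial one, which from the same conformer would give the cis isomer.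

Step 10
Reactants: 19
Product: 20 2-(trimethylsilyl)ethyl (1R,4aS,5S,8aS)-5-{2-[(tert-butyldimethylsilyl)oxy]ethyl}-4a-methyl-6-methylidenedecahydronaphthalene-1-carboxylate and its (1S) epimer
Conditions: Ph3PCH3Br, KN(SiMe3)2, THF, 0 to 50 °C
Reagents that add atoms: methyltriphenylphosphonium bromide, C[P+](c1ccccc1)(c1ccccc1)c1ccccc1.[Br-]
Why: Wittig methylenation of the hindered C8 ketone installs C17; the ylide is too weak a base to enolise the ester, and any reversible enolisation of the ketone returns C9 to the stable equatorial arrangement. The step removes the only site more acidic than C4–H.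

Step 11
Reactants: 20
Product: 22 2-(trimethylsilyl)ethyl (1S,4aR,5S,8aR)-5-{2-[(tert-butyldimethylsilyl)oxy]ethyl}-1,4a-dimethyl-6-methylidenedecahydronaphthalene-1-carboxylate, via lithium ester enolate 21 (not isolated)
Conditions: LiN(i-Pr)2, THF/DMPU, −78 to −20 °C; MeI, −78 °C to rt
Reagents that add atoms: iodomethane, CI
Why: Both C4 epimers give the same exocyclic lithium enolate, and methyl iodide should approach from the equatorial α face, away from the axial C20 methyl, leaving the ester axial as in the podocarpic acid series (stereoselective ester enolate alkylation); this sets C4.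

Step 12
Reactants: 22
Product: 23 2-(trimethylsilyl)ethyl (1S,4aR,5S,8aR)-5-(2-hydroxyethyl)-1,4a-dimethyl-6-methylidenedecahydronaphthalene-1-carboxylate
Conditions: camphorsulfonic acid (10 mol%), MeOH/CH2Cl2, 0 °C
Reagents that add atoms: none
Why: Acid-catalysed methanolysis of the primary silyl ether; the silylethyl ester and the exocyclic alkene should tolerate catalytic sulfonic acid at 0 °C.

Step 13
Reactants: 23
Product: 24 2-(trimethylsilyl)ethyl (1S,4aR,5S,8aR)-5-(2-iodoethyl)-1,4a-dimethyl-6-methylidenedecahydronaphthalene-1-carboxylate
Conditions: I2, PPh3, imidazole, CH2Cl2, 0 °C to rt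
Reagents that add atoms: iodine, [I][I]
Why: Appel-type iodination (SN2 at the primary alkoxyphosphonium carbon); imidazole buffers the acid, so the exocyclic alkene should not migrate.

Step 14
Reactants: 25 but-2-yn-1-ol
Product: 26 (but-2-yn-1-yloxy)(tert-butyl)dimethylsilane
Conditions: t-BuMe2SiCl, imidazole, CH2Cl2, rt
Reagents that add atoms: tert-butyldimethylsilyl chloride, CC(C)(C)[Si](C)(C)Cl
Why: Silylation of the propargylic alcohol; the bulky silyloxymethyl group steers the hydrometalation that follows.

Step 15
Reactants: 26
Product: 28 tert-butyl{[(2E)-3-iodobut-2-en-1-yl]oxy}dimethylsilane, via alkenylzirconocene chloride 27 (not isolated)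
Conditions: Cp2Zr(H)Cl (2.2 equiv), THF, 50 °C; then I2, 0 °C
Reagents that add atoms: iodine, [I][I]
Why: syn-Hydrozirconation, equilibrated by excess reagent to place zirconium on the carbon remote from the silyloxymethyl group, then iodinolysis with retention; iodine ends trans to CH2O and methyl cis, which is the C13=C14 geometry of the target.

Step 16
Reactants: 24; 28
Product: 30 2-(trimethylsilyl)ethyl (1S,4aR,5S,8aR)-5-[(3E)-5-[(tert-butyldimethylsilyl)oxy]-3-methylpent-3-en-1-yl]-1,4a-dimethyl-6-methylidenedecahydronaphthalene-1-carboxylate, via alkylzinc iodide 29 (not isolated)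
Conditions: Zn (activated with BrCH2CH2Br, Me3SiCl), LiCl, THF, 40 °C; then 28, Pd(dppf)Cl2 (5 mol%), rt to 40 °C
Reagents that add atoms: none
Why: Zinc insertion gives a primary alkylzinc iodide that tolerates the ester and the alkene; Negishi coupling (oxidative addition of the alkenyl iodide to zerovalent palladium, transmetalation, reductive elimination) forms C12–C13 with retention of the alkene geometry, and the bidentate ligand favours reductive elimination over β-hydride elimination.

Step 17
Reactants: 30
Product: 31 2-(trimethylsilyl)ethyl (1S,4aR,5S,8aR)-5-[(3E)-5-hydroxy-3-methylpent-3-en-1-yl]-1,4a-dimethyl-6-methylidenedecahydronaphthalene-1-carboxylate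
Conditions: pyridinium p-toluenesulfonate, MeOH, rt
Reagents that add atoms: none
Why: Mild acid methanolysis of the allylic primary silyl ether; the conditions are too weak to ionise the allylic alcohol or to cleave the silylethyl ester.

Step 18
Reactants: 31; 32 hexadecanoyl chloride
Product: 33 2-(trimethylsilyl)ethyl (1S,4aR,5S,8aR)-5-[(3E)-5-(hexadecanoyloxy)-3-methylpent-3-en-1-yl]-1,4a-dimethyl-6-methylidenedecahydronaphthalene-1-carboxylate
Conditions: pyridine, 4-(dimethylamino)pyridine (cat.), CH2Cl2, 0 °C to rt
Reagents that add atoms: none
Why: Nucleophile-catalysed O-acylation of the primary allylic alcohol; with the acid still masked there is no competing acyl acceptor.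

Step 19
Reactants: 33
Product: 34 (1S,4aR,5S,8aR)-5-[(3E)-5-(hexadecanoyloxy)-3-methylpent-3-en-1-yl]-1,4a-dimethyl-6-methylidenedecahydronaphthalene-1-carboxylic acid (target)
Conditions: Bu4NF, THF, 0 °C to rt; aq NH4Cl
Reagents that add atoms: none
Why: Fluoride attacks silicon and the ester fragments to ethene and the carboxylate (fluoride-induced β-elimination), so the hindered carbonyl is never attacked; the palmitate, a plain primary alkyl ester, should survive a short exposure at low temperature.

## Compound list

1 | 3-chloropropan-1-ol | OCCCCl | starting material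
2 | 3-ethoxycyclohex-2-en-1-one | CCOC1=CC(=O)CCC1 | starting material
3 | chloromagnesium 3-(chloromagnesio)propan-1-olate (Normant-type Grignard reagent) | Cl[Mg]CCCO[Mg]Cl | intermediate
4 | 3-(3-hydroxypropyl)cyclohex-2-en-1-one | O=C1C=C(CCCO)CCC1 | intermediate
5 | 3-(3-chloropropyl)cyclohex-2-en-1-one | O=C1C=C(CCCCl)CCC1 | intermediate
6 | trimethylaluminium | C[Al](C)C | starting material
7 | allyl iodide (3-iodoprop-1-ene) | C=CCI | starting material
8 | dimethylaluminium (3R)-3-(3-chloropropyl)-3-methylcyclohex-1-en-1-olate | ClCCC[C@@]1(C)CCCC(O[Al](C)C)=C1 | intermediate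
9 | (2R,3R)-3-(3-chloropropyl)-3-methyl-2-(prop-2-en-1-yl)cyclohexan-1-one | ClCCC[C@@]1(C)CCCC(=O)[C@@H]1CC=C | intermediate
10 | [(1R,2R)-2-(3-chloropropyl)-2-methyl-6-oxocyclohexyl]acetaldehyde | ClCCC[C@@]1(C)CCCC(=O)[C@@H]1CC=O | intermediate
11 | (2R,3R)-3-(3-chloropropyl)-2-(2-hydroxyethyl)-3-methylcyclohexan-1-one | ClCCC[C@@]1(C)CCCC(=O)[C@@H]1CCO | intermediate
12 | (2R,3R)-2-{2-[(tert-butyldimethylsilyl)oxy]ethyl}-3-(3-chloropropyl)-3-methylcyclohexan-1-one | ClCCC[C@@]1(C)CCCC(=O)[C@@H]1CCO[Si](C)(C)C(C)(C)C | intermediate
13 | 2-(trimethylsilyl)ethan-1-ol | OCC[Si](C)(C)C | starting material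
14 | 2,2,6-trimethyl-4H-1,3-dioxin-4-one | CC1=CC(=O)OC(C)(C)O1 | starting material
15 | acetylketene (3-oxobut-1-en-1-one) | CC(=O)C=C=O | intermediate
16 | 2-(trimethylsilyl)ethyl 3-oxobutanoate | CC(=O)CC(=O)OCC[Si](C)(C)C | intermediate
17 | 2-(trimethylsilyl)ethyl 2-acetyl-5-[(1S,2R)-2-{2-[(tert-butyldimethylsilyl)oxy]ethyl}-1-methyl-3-oxocyclohexyl]pentanoate (both C4 epimers) | CC(=O)C(CCC[C@@]1(C)CCCC(=O)[C@@H]1CCO[Si](C)(C)C(C)(C)C)C(=O)OCC[Si](C)(C)C | intermediate
18 | 2-(trimethylsilyl)ethyl 5-[(1S,2R)-2-{2-[(tert-butyldimethylsilyl)oxy]ethyl}-1-methyl-3-oxocyclohexyl]-2-diazopentanoate | C[Si](C)(C)CCOC(=O)C(=[N+]=[N-])CCC[C@@]1(C)CCCC(=O)[C@@H]1CCO[Si](C)(C)C(C)(C)C | intermediate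
19 | 2-(trimethylsilyl)ethyl (1R,4aS,5R,8aS)-5-{2-[(tert-butyldimethylsilyl)oxy]ethyl}-4a-methyl-6-oxodecahydronaphthalene-1-carboxylate (drawn; the (1S) epimer is also formed) | O=C1CC[C@@H]2[C@](C)(CCC[C@H]2C(=O)OCC[Si](C)(C)C)[C@H]1CCO[Si](C)(C)C(C)(C)C | intermediate
20 | 2-(trimethylsilyl)ethyl (1R,4aS,5S,8aS)-5-{2-[(tert-butyldimethylsilyl)oxy]ethyl}-4a-methyl-6-methylidenedecahydronaphthalene-1-carboxylate (drawn; with its (1S) epimer) | C=C1CC[C@@H]2[C@](C)(CCC[C@H]2C(=O)OCC[Si](C)(C)C)[C@H]1CCO[Si](C)(C)C(C)(C)C | intermediate
21 | lithium enolate of 20 at C4 (exocyclic C4=C(OLi)OCH2CH2SiMe3; C5, C9, C10 as in 20) | C=C1CC[C@@H]2[C@](C)(CCCC2=C(O[Li])OCC[Si](C)(C)C)[C@H]1CCO[Si](C)(C)C(C)(C)C | intermediate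
22 | 2-(trimethylsilyl)ethyl (1S,4aR,5S,8aR)-5-{2-[(tert-butyldimethylsilyl)oxy]ethyl}-1,4a-dimethyl-6-methylidenedecahydronaphthalene-1-carboxylate | C=C1CC[C@@H]2[C@](C)(CCC[C@]2(C)C(=O)OCC[Si](C)(C)C)[C@H]1CCO[Si](C)(C)C(C)(C)C | intermediate
23 | 2-(trimethylsilyl)ethyl (1S,4aR,5S,8aR)-5-(2-hydroxyethyl)-1,4a-dimethyl-6-methylidenedecahydronaphthalene-1-carboxylate | C=C1CC[C@@H]2[C@](C)(CCC[C@]2(C)C(=O)OCC[Si](C)(C)C)[C@H]1CCO | intermediate
24 | 2-(trimethylsilyl)ethyl (1S,4aR,5S,8aR)-5-(2-iodoethyl)-1,4a-dimethyl-6-methylidenedecahydronaphthalene-1-carboxylate | C=C1CC[C@@H]2[C@](C)(CCC[C@]2(C)C(=O)OCC[Si](C)(C)C)[C@H]1CCI | intermediate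
25 | but-2-yn-1-ol | CC#CCO | starting material
26 | (but-2-yn-1-yloxy)(tert-butyl)dimethylsilane | CC#CCO[Si](C)(C)C(C)(C)C | intermediate
27 | chlorobis(η5-cyclopentadienyl){(2E)-4-[(tert-butyldimethylsilyl)oxy]but-2-en-2-yl}zirconium | C/C(=C\CO[Si](C)(C)C(C)(C)C)[Zr](Cl)(C1C=CC=C1)C1C=CC=C1 | intermediate
28 | tert-butyl{[(2E)-3-iodobut-2-en-1-yl]oxy}dimethylsilane | I/C(C)=C/CO[Si](C)(C)C(C)(C)C | intermediate
29 | alkylzinc iodide derived from 24 (C12–ZnI in place of C12–I) | C=C1CC[C@@H]2[C@](C)(CCC[C@]2(C)C(=O)OCC[Si](C)(C)C)[C@H]1CC[Zn]I | intermediate
30 | 2-(trimethylsilyl)ethyl (1S,4aR,5S,8aR)-5-[(3E)-5-[(tert-butyldimethylsilyl)oxy]-3-methylpent-3-en-1-yl]-1,4a-dimethyl-6-methylidenedecahydronaphthalene-1-carboxylate | C=C1CC[C@@H]2[C@](C)(CCC[C@]2(C)C(=O)OCC[Si](C)(C)C)[C@H]1CC/C(C)=C/CO[Si](C)(C)C(C)(C)C | intermediate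
31 | 2-(trimethylsilyl)ethyl (1S,4aR,5S,8aR)-5-[(3E)-5-hydroxy-3-methylpent-3-en-1-yl]-1,4a-dimethyl-6-methylidenedecahydronaphthalene-1-carboxylate | C=C1CC[C@@H]2[C@](C)(CCC[C@]2(C)C(=O)OCC[Si](C)(C)C)[C@H]1CC/C(C)=C/CO | intermediate
32 | hexadecanoyl chloride (palmitoyl chloride) | CCCCCCCCCCCCCCCC(=O)Cl | starting material
33 | 2-(trimethylsilyl)ethyl (1S,4aR,5S,8aR)-5-[(3E)-5-(hexadecanoyloxy)-3-methylpent-3-en-1-yl]-1,4a-dimethyl-6-methylidenedecahydronaphthalene-1-carboxylate | C=C1CC[C@@H]2[C@](C)(CCC[C@]2(C)C(=O)OCC[Si](C)(C)C)[C@H]1CC/C(C)=C/COC(=O)CCCCCCCCCCCCCCC | intermediate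
34 | (1S,4aR,5S,8aR)-5-[(3E)-5-(hexadecanoyloxy)-3-methylpent-3-en-1-yl]-1,4a-dimethyl-6-methylidenedecahydronaphthalene-1-carboxylic acid | C=C1CC[C@@H]2[C@](C)(CCC[C@]2(C)C(=O)O)[C@H]1CC/C(C)=C/COC(=O)CCCCCCCCCCCCCCC | target

## Step count and least certain steps

Total step count: 19. Longest linear sequence: 16 (steps 1–5, 7–13, 16–19); step 6 prepares 16 and steps 14–15 prepare 28.

Step 9 (key step). The most likely failure is hydride migration from C3 to the carbenoid carbon outrunning insertion. Insertion from the minor chair with an axial tether would erode the trans fusion, and attack of the carbenoid on the ester's own CH2Si group is also possible. The fallback gives up the de novo closure of ring A and is a chiral-pool relay by known reactions. It sets out from 13, which esterifies commercial trans-communic acid under Mitsunobu conditions (PPh3, diisopropyl azodicarboxylate) to the 2-(trimethylsilyl)ethyl ester of trans-communic acid F1. One equivalent of ozone at −78 °C (CH2Cl2–pyridine, dye end point, PPh3 work-up) should cleave the trisubstituted C12=C13 bond of the side-chain diene ahead of the exocyclic alkene and give the C12 aldehyde F2. NaBH4 reduction returns to the route at 23.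

Step 3. The likely failures are slow C-allylation of the aluminium enolate, so that it is merely protonated on work-up, and poor facial discrimination at C9, because methyl and the chain on C10 differ little in size. The fallback replaces substrate control by catalyst control. It sets out from 5: the same conjugate addition is run, 8 is trapped with allyl chloroformate as the allyl enol carbonate F3, and a palladium-catalysed decarboxylative asymmetric allylation (Pd2(dba)3, Trost bisphosphine ligand of the appropriate antipode) delivers the allyl group to the required face. It returns at 9.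

Step 16. The likely failures are incomplete zinc insertion or protonolysis of the alkylzinc reagent, and β-hydride elimination from the alkylpalladium intermediate before reductive elimination. The fallback builds the trisubstituted alkene by carbometalation instead of cross-coupling. It sets out from 24: displacement with lithium acetylide–ethylenediamine in DMSO gives the terminal alkyne F4 (the same compound as A2). Cp2ZrCl2-catalysed methylalumination with Me3Al, ate formation with n-BuLi and addition to paraformaldehyde then return to the route at 31.

Step 19. The likely failure is fluoride-mediated loss or migration of the palmitate while the hindered silylethyl ester fragments only slowly. The fallback inverts the order of the last two operations. It sets out from 31: Bu4NF gives isocupressic acid F5, whose primary allylic hydroxyl is then acylated with 32 in pyridine. The hindered acid can at most form a mixed anhydride, which the aqueous bicarbonate work-up hydrolyses. It returns at 34.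

## Further compounds

F1 | step 9 | 2-(trimethylsilyl)ethyl (1S,4aR,5S,8aR)-1,4a-dimethyl-6-methylidene-5-[(2E)-3-methylpenta-2,4-dien-1-yl]decahydronaphthalene-1-carboxylate (silylethyl trans-communate) | C=C1CC[C@@H]2[C@](C)(CCC[C@]2(C)C(=O)OCC[Si](C)(C)C)[C@H]1C/C=C(\C)C=C
F2 | step 9 | 2-(trimethylsilyl)ethyl (1S,4aR,5S,8aR)-1,4a-dimethyl-6-methylidene-5-(2-oxoethyl)decahydronaphthalene-1-carboxylate | C=C1CC[C@@H]2[C@](C)(CCC[C@]2(C)C(=O)OCC[Si](C)(C)C)[C@H]1CC=O
F3 | step 3 | (3R)-3-(3-chloropropyl)-3-methylcyclohex-1-en-1-yl prop-2-en-1-yl carbonate | ClCCC[C@@]1(C)CCCC(OC(=O)OCC=C)=C1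
F4 | step 16 | 2-(trimethylsilyl)ethyl (1S,4aR,5S,8aR)-5-(but-3-yn-1-yl)-1,4a-dimethyl-6-methylidenedecahydronaphthalene-1-carboxylate | C=C1CC[C@@H]2[C@](C)(CCC[C@]2(C)C(=O)OCC[Si](C)(C)C)[C@H]1CCC#C
F5 | step 19 | (1S,4aR,5S,8aR)-5-[(3E)-5-hydroxy-3-methylpent-3-en-1-yl]-1,4a-dimethyl-6-methylidenedecahydronaphthalene-1-carboxylic acid (isocupressic acid) | C=C1CC[C@@H]2[C@](C)(CCC[C@]2(C)C(=O)O)[C@H]1CC/C(C)=C/CO
A1 | alternative 1 | 2-(trimethylsilyl)ethyl ester of the target, identical with 33 | C=C1CC[C@@H]2[C@](C)(CCC[C@]2(C)C(=O)OCC[Si](C)(C)C)[C@H]1CC/C(C)=C/COC(=O)CCCCCCCCCCCCCCC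
A2 | alternative 1 | 2-(trimethylsilyl)ethyl (1S,4aR,5S,8aR)-5-(but-3-yn-1-yl)-1,4a-dimethyl-6-methylidenedecahydronaphthalene-1-carboxylate (terminal alkyne, C13≡C14) | C=C1CC[C@@H]2[C@](C)(CCC[C@]2(C)C(=O)OCC[Si](C)(C)C)[C@H]1CCC#C
A3 | alternative 2 | trans-fused Δ6-octalin with methyl esters at C19 and C11 and C17 as a tert-butyldimethylsilyloxymethyl group on C8 | CC(C)(C)[Si](C)(C)OC[C@H]1C=C[C@@H]2[C@](C)(CCC[C@]2(C)C(=O)OC)[C@H]1C(=O)OC
A4 | alternative 2 | methyl (2E,7S,8E,10E)-12-[(tert-butyldimethylsilyl)oxy]-7-(methoxycarbonyl)-3,7-dimethyldodeca-2,8,10-trienoate | COC(=O)/C=C(\C)CCC[C@](C)(C(=O)OC)/C=C/C=C/CO[Si](C)(C)C(C)(C)C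
A5 | alternative 3 | trans-decalin C4–H methyl ester (C4 epimers, equatorial ester drawn) with a tert-butyldimethylsilyloxy group on C8 and a 2-(4-methoxybenzyloxy)ethyl group on C9 | CC(C)(C)[Si](C)(C)O[C@@H]1CC[C@@H]2[C@](C)(CCC[C@H]2C(=O)OC)[C@H]1CCOCc1ccc(OC)cc1
A6 | alternative 3 | methyl (E)-cyclodec-1-ene-1-carboxylate bearing 5-(tert-butyldimethylsilyloxy), 6-[2-(4-methoxybenzyloxy)ethyl] and 7-methylidene groups (C8 and C9 as in A5) | CC(C)(C)[Si](C)(C)O[C@@H]1CC/C=C(C(=O)OC)\CCCC(=C)[C@H]1CCOCc1ccc(OC)cc1
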